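The target is a flavanone–flavone dimer whose only stereocentre is C2 of the flavanone. The route rests on the C3–C4 bond of the flavanone pyranone ring (ring C): C3 is a bare methylene, C4 an aryl ketone carbon on ring A, and C2 carries O1, the B-ring aryl and one hydrogen. A salicylaldehyde-type aldehyde (future C4) whose ortho oxygen bears a 1-arylvinyl group (O1–C2=C3H2) is therefore cyclised by rhodium-catalysed enantioselective hydroacylation: one isomerisation forms C3–C4, closes ring C and places the formyl hydrogen on C2 as 2S. The achiral precursor already contains the benzyl-protected apigenin unit and comes from Petasis methylenation of an aryl ester followed by Suzuki coupling.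

Key step: step 9

Remark on the chemistry: 2,6-dihydroxy-4-methoxybenzaldehyde (4) is assumed to be purchasable, like apigenin (1) and 3-bromo-4-methoxybenzoic acid (6); the bisphosphine enantiomer used in step 9 is the one that a model cyclisation assigns to the 2S product.

Step 1
Reactants: 1 apigenin
Product: 2 tri-O-benzylapigenin
Conditions: BnBr (4 equiv), K2CO3 (5 equiv), DMF, 80 °C
Reagents that add atoms: benzyl bromide, BrCc1ccccc1
Why: Williamson O-benzylation of all three phenols, the chelated 5-OH needing the excess of base and the heat.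

Step 2
Reactants: 2 tri-O-benzylapigenin
Product: 3 8-iodo-tri-O-benzylapigenin
Conditions: I2 (1.1 equiv), CF3CO2Ag (1.1 equiv), CH2Cl2, 0 °C to rt, dark
Reagents that add atoms: iodine, II
Why: Electrophilic aromatic iodination with silver-activated iodine, which on a 5,7-dialkoxyflavone should go to C8 (para to the 5-oxygen, ortho to the 7-oxygen) rather than to C6.

Step 3
Reactants: 4 2,6-dihydroxy-4-methoxybenzaldehyde
Product: 5 2-(benzyloxy)-6-hydroxy-4-methoxybenzaldehyde
Conditions: BnBr (1.0 equiv), K2CO3 (1.1 equiv), acetone, 56 °C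
Reagents that add atoms: benzyl bromide, BrCc1ccccc1
Why: Williamson mono-benzylation of a substrate with two equivalent hydroxyls, so only one regioisomer can form, and the remaining chelated hydroxyl is less reactive, which restrains dibenzylation.

Step 4
Reactants: 5 2-(benzyloxy)-6-hydroxy-4-methoxybenzaldehyde; 6 3-bromo-4-methoxybenzoic acid
Product: 7 3-(benzyloxy)-2-formyl-5-methoxyphenyl 3-bromo-4-methoxybenzoate
Conditions: DCC (1.2 equiv), DMAP (0.2 equiv), CH2Cl2, 0 °C to rt
Reagents that add atoms: none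
Why: Steglich esterification, in which DMAP-mediated acyl transfer should acylate the hydrogen-bonded phenol under neutral conditions.

Step 5
Reactants: 7 formyl aryl ester
Product: 8 3-(benzyloxy)-2-(1,3-dioxolan-2-yl)-5-methoxyphenyl 3-bromo-4-methoxybenzoate
Conditions: Me3SiOCH2CH2OSiMe3 (2 equiv), Me3SiOSO2CF3 (5 mol%), CH2Cl2, −78 to −20 °C; pyridine quench
Reagents that add atoms: 1,2-bis(trimethylsilyloxy)ethane, C[Si](C)(C)OCCO[Si](C)(C)C
Why: Noyori acetalisation under aprotic conditions at low temperature masks the aldehyde before the carbonyl methylenation without transesterifying the aryl ester.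

Step 6
Reactants: 8 dioxolane aryl ester
Product: 9 2-[2-(benzyloxy)-6-{[1-(3-bromo-4-methoxyphenyl)ethenyl]oxy}-4-methoxyphenyl]-1,3-dioxolane
Conditions: Cp2TiMe2 (3 equiv), toluene, 70 °C, dark; filtration through basic Al2O3
Reagents that add atoms: dimethyltitanocene Cp2TiMe2, [CH3-].[CH3-].[Ti+4].c1cc[cH-]c1.c1cc[cH-]c1
Why: Petasis methylenation, in which thermally generated Cp2Ti=CH2 should convert the aryl ester carbonyl into the 1-arylvinyl aryl ether through an oxatitanacyclobutane while acetal, benzyl ethers and aryl bromide stay inert.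

Step 7
Reactants: 9 bromo enol ether dioxolane; 3 8-iodo-tri-O-benzylapigenin
Product: 11 dioxolane-protected biaryl enol ether (8-aryl-tri-O-benzylapigenin), via pinacol arylboronate 10 (not isolated)
Conditions: B2pin2 (1.1 equiv), PdCl2(dppf) (5 mol%), KOAc (3 equiv), 1,4-dioxane, 90 °C; then 3 (0.9 equiv), Pd(OAc)2 (5 mol%), SPhos (10 mol%), K3PO4 (3 equiv), H2O, 90 °C
Reagents that add atoms: none
Why: One-pot Miyaura borylation and Suzuki–Miyaura coupling with boron on the less hindered partner, in which SPhos-ligated zerovalent palladium should join the tri-ortho-substituted biaryl while the basic medium preserves acetal and enol ether.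

Step 8
Reactants: 11 dioxolane-protected biaryl enol ether
Product: 12 2-(benzyloxy)-6-{[1-(3-{5,7-bis(benzyloxy)-2-[4-(benzyloxy)phenyl]-4-oxo-4H-chromen-8-yl}-4-methoxyphenyl)ethenyl]oxy}-4-methoxybenzaldehyde
Conditions: PPTS (0.1 equiv), acetone–H2O (20:1), 0 °C; NaHCO3 quench at full conversion
Reagents that add atoms: water, O
Why: Acid-catalysed acetal hydrolysis, in which the oxocarbenium ion of this benzylidene acetal is stabilised by three ring oxygens, so its cleavage should be much faster than C-protonation of the aryl enol ether.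

Step 9
Reactants: 12 enol-ether aldehyde
Product: 13 (2S)-5-(benzyloxy)-2-(3-{5,7-bis(benzyloxy)-2-[4-(benzyloxy)phenyl]-4-oxo-4H-chromen-8-yl}-4-methoxyphenyl)-7-methoxy-2,3-dihydro-4H-chromen-4-one
Conditions: [Rh(cod)Cl]2 (5 mol%), DTBM-SEGPHOS (10 mol%, enantiomer giving 2S), NaB[3,5-(CF3)2C6H3]4 (10 mol%), 1,4-dioxane, 60 °C, argon
Reagents that add atoms: none
Why: Proposed new method: a cationic bisphosphine complex of monovalent rhodium should insert into the aldehyde C–H bond of 12 to give an acyl hydride of trivalent rhodium, the 1,1-disubstituted enol ether then inserts into Rh–H so that hydride goes to the oxygen- and aryl-bearing carbon (future C2) and rhodium to the terminal CH2 (future C3), and C–C reductive elimination from the seven-membered acyl alkyl rhodacycle forms the C3–C4 bond. The closest known reaction types are the rhodium-catalysed endo- and enantioselective hydroacylation of ortho-allylbenzaldehydes with 1,1-disubstituted alkenes to six-membered aryl ketones and the same catalysis on N-vinylindole-2-carbaldehydes, where hydride is likewise delivered to a heteroatom-bearing alkene carbon, and the new element is an O-aryl 1-arylvinyl ether as the alkene. Ring C closes in a 6-endo-trig sense (acyl carbon onto the alkene terminus), whereas the 5-exo alternative would require reductive elimination at a fully substituted carbon to a quaternary 2-aryl-2-methylbenzofuran-3-one and is expected to be slow and reversible. The C2 stereocentre is set when hydride is transferred to one enantiotopic face of the enol ether inside the chiral pocket of the bisphosphine, so it is under catalyst control and the ligand enantiomer is fixed on a simpler model. The step needs six- over five-membered regioselectivity, enantioselectivity and suppression of decarbonylation, which are secured respectively by the 1,1-disubstitution of the alkene, by the ligand, and by the alkene being held next to rhodium through O1 while the 5-benzyloxy group prevents the unproductive phenoxide chelation that a free 5-OH would give.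

Step 10
Reactants: 13 (2S)-tetra-O-benzyl dihydrobiflavone
Product: 14 target, (2S)-2-{3-[5,7-dihydroxy-2-(4-hydroxyphenyl)-4-oxo-4H-chromen-8-yl]-4-methoxyphenyl}-5-hydroxy-7-methoxy-2,3-dihydro-4H-chromen-4-one
Conditions: H2 (1 atm), 10% Pd/C, THF–MeOH (1:1), rt
Reagents that add atoms: none
Why: Hydrogenolysis of the four aryl benzyl ethers under neutral conditions should leave the flavone double bond, the base-labile flavanone and its C2 configuration untouched.

Compound list
1 | apigenin, 5,7-dihydroxy-2-(4-hydroxyphenyl)-4H-chromen-4-one | O=c1cc(-c2ccc(O)cc2)oc2cc(O)cc(O)c12 | starting material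
2 | 5,7-bis(benzyloxy)-2-[4-(benzyloxy)phenyl]-4H-chromen-4-one | O=c1cc(-c2ccc(OCc3ccccc3)cc2)oc2cc(OCc3ccccc3)cc(OCc3ccccc3)c12 | intermediate
3 | 5,7-bis(benzyloxy)-2-[4-(benzyloxy)phenyl]-8-iodo-4H-chromen-4-one | O=c1cc(-c2ccc(OCc3ccccc3)cc2)oc2c(I)c(OCc3ccccc3)cc(OCc3ccccc3)c12 | intermediate
4 | 2,6-dihydroxy-4-methoxybenzaldehyde | COc1cc(O)c(C=O)c(O)c1 | starting material
5 | 2-(benzyloxy)-6-hydroxy-4-methoxybenzaldehyde | COc1cc(O)c(C=O)c(OCc2ccccc2)c1 | intermediate
6 | 3-bromo-4-methoxybenzoic acid | COc1ccc(C(=O)O)cc1Br | starting material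
7 | 3-(benzyloxy)-2-formyl-5-methoxyphenyl 3-bromo-4-methoxybenzoate | COc1cc(OCc2ccccc2)c(C=O)c(OC(=O)c2ccc(OC)c(Br)c2)c1 | intermediate
8 | 3-(benzyloxy)-2-(1,3-dioxolan-2-yl)-5-methoxyphenyl 3-bromo-4-methoxybenzoate | COc1cc(OCc2ccccc2)c(C2OCCO2)c(OC(=O)c2ccc(OC)c(Br)c2)c1 | intermediate
9 | 2-[2-(benzyloxy)-6-{[1-(3-bromo-4-methoxyphenyl)ethenyl]oxy}-4-methoxyphenyl]-1,3-dioxolane | COc1cc(OCc2ccccc2)c(C2OCCO2)c(OC(=C)c2ccc(OC)c(Br)c2)c1 | intermediate
10 | 2-[2-(benzyloxy)-4-methoxy-6-({1-[4-methoxy-3-(4,4,5,5-tetramethyl-1,3,2-dioxaborolan-2-yl)phenyl]ethenyl}oxy)phenyl]-1,3-dioxolane | COc1cc(OCc2ccccc2)c(C2OCCO2)c(OC(=C)c2ccc(OC)c(B3OC(C)(C)C(C)(C)O3)c2)c1 | intermediate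
11 | 5,7-bis(benzyloxy)-2-[4-(benzyloxy)phenyl]-8-[5-(1-{[3-(benzyloxy)-2-(1,3-dioxolan-2-yl)-5-methoxyphenyl]oxy}ethenyl)-2-methoxyphenyl]-4H-chromen-4-one | COc1cc(OCc2ccccc2)c(C2OCCO2)c(OC(=C)c2ccc(OC)c(-c3c(OCc4ccccc4)cc(OCc4ccccc4)c4c(=O)cc(-c5ccc(OCc6ccccc6)cc5)oc34)c2)c1 | intermediate
12 | 2-(benzyloxy)-6-{[1-(3-{5,7-bis(benzyloxy)-2-[4-(benzyloxy)phenyl]-4-oxo-4H-chromen-8-yl}-4-methoxyphenyl)ethenyl]oxy}-4-methoxybenzaldehyde | COc1cc(OCc2ccccc2)c(C=O)c(OC(=C)c2ccc(OC)c(-c3c(OCc4ccccc4)cc(OCc4ccccc4)c4c(=O)cc(-c5ccc(OCc6ccccc6)cc5)oc34)c2)c1 | intermediate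
13 | (2S)-5-(benzyloxy)-2-(3-{5,7-bis(benzyloxy)-2-[4-(benzyloxy)phenyl]-4-oxo-4H-chromen-8-yl}-4-methoxyphenyl)-7-methoxy-2,3-dihydro-4H-chromen-4-one | COc1cc(OCc2ccccc2)c2c(c1)O[C@H](c1ccc(OC)c(-c3c(OCc4ccccc4)cc(OCc4ccccc4)c4c(=O)cc(-c5ccc(OCc6ccccc6)cc5)oc34)c1)CC2=O | intermediate
14 | (2S)-2-{3-[5,7-dihydroxy-2-(4-hydroxyphenyl)-4-oxo-4H-chromen-8-yl]-4-methoxyphenyl}-5-hydroxy-7-methoxy-2,3-dihydro-4H-chromen-4-one (CNP0169789.1) | COc1cc(O)c2c(c1)O[C@H](c1ccc(OC)c(-c3c(O)cc(O)c4c(=O)cc(-c5ccc(O)cc5)oc34)c1)CC2=O | target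

Total step count: 10. Longest linear sequence: 8 steps (4 to 14, steps 3 to 10); the apigenin branch (steps 1 and 2) joins at step 7.

Steps most likely to fail

1. Step 9 (key step, proposed new method). What may go wrong: decarbonylation of the acyl rhodium hydride before the alkene inserts, closure in the 5-exo sense, acid-type cleavage of the enol ether by the cationic metal, or poor facial selectivity in the hydride transfer. The fallback uses known radical chemistry and forms the same bond. It sets out from 12: a thiol-catalysed radical-chain hydroacylation (methyl thioglycolate as polarity-reversal catalyst, di-tert-butyl hyponitrite as initiator, 1,4-dioxane, 60 °C) should let the aroyl radical close 6-endo onto the enol-ether CH2, and the resulting benzylic α-oxy radical takes hydrogen from the thiol, giving the racemic tetra-O-benzyl dihydrobiflavone F1. Preparative HPLC on an amylose tris(3,5-dimethylphenylcarbamate) phase then separates the enantiomers; the 2S enantiomer is 13, where the route is rejoined, and the 2R enantiomer is discarded.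

2. Step 8. What may go wrong: competing C-protonation and hydrolysis of the 1-arylvinyl ether while the acetal is being cleaved. The fallback changes the mask to one that is removed without acid. It sets out from 7: 1,3-propanedithiol and BF3·OEt2 in CH2Cl2 at 0 °C should give the dithiane ester F2. Petasis methylenation (Cp2TiMe2, toluene, 70 °C) then gives the dithiane enol ether F3. The one-pot borylation and Suzuki–Miyaura coupling with 3 under the conditions of step 7 proceeds through the pinacol boronate F4 (not isolated) to the biaryl dithiane F5. S-Alkylative hydrolysis at neutral pH (MeI, CaCO3, MeCN–H2O, 45 °C) releases the aldehyde and comes back to the route at 12.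

3. Step 7. What may go wrong: protodeboronation of the arylboronate in hot aqueous base and slow transmetalation or reductive elimination at the doubly ortho-substituted C8 of the flavone, so that the coupling stalls. The fallback replaces boron and base by tin under neutral conditions. It sets out from 9: Me3SnSnMe3 with Pd(PPh3)4 in toluene at 100 °C should give the aryltrimethylstannane F6, and a Stille coupling with 3 (Pd(PPh3)4, CuI, CsF, DMF, 45 °C) comes back to the route at 11.

Further compounds
F1 | step 9 | racemic 5-(benzyloxy)-2-(3-{5,7-bis(benzyloxy)-2-[4-(benzyloxy)phenyl]-4-oxo-4H-chromen-8-yl}-4-methoxyphenyl)-7-methoxy-2,3-dihydro-4H-chromen-4-one | COc1cc(OCc2ccccc2)c2c(c1)OC(c1ccc(OC)c(-c3c(OCc4ccccc4)cc(OCc4ccccc4)c4c(=O)cc(-c5ccc(OCc6ccccc6)cc5)oc34)c1)CC2=O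
F2 | step 8 | 3-(benzyloxy)-2-(1,3-dithian-2-yl)-5-methoxyphenyl 3-bromo-4-methoxybenzoate | COc1cc(OCc2ccccc2)c(C2SCCCS2)c(OC(=O)c2ccc(OC)c(Br)c2)c1
F3 | step 8 | 2-[2-(benzyloxy)-6-{[1-(3-bromo-4-methoxyphenyl)ethenyl]oxy}-4-methoxyphenyl]-1,3-dithiane | COc1cc(OCc2ccccc2)c(C2SCCCS2)c(OC(=C)c2ccc(OC)c(Br)c2)c1
F4 | step 8 | 2-[2-(benzyloxy)-4-methoxy-6-({1-[4-methoxy-3-(4,4,5,5-tetramethyl-1,3,2-dioxaborolan-2-yl)phenyl]ethenyl}oxy)phenyl]-1,3-dithiane | COc1cc(OCc2ccccc2)c(C2SCCCS2)c(OC(=C)c2ccc(OC)c(B3OC(C)(C)C(C)(C)O3)c2)c1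
F5 | step 8 | 5,7-bis(benzyloxy)-2-[4-(benzyloxy)phenyl]-8-[5-(1-{[3-(benzyloxy)-2-(1,3-dithian-2-yl)-5-methoxyphenyl]oxy}ethenyl)-2-methoxyphenyl]-4H-chromen-4-one | COc1cc(OCc2ccccc2)c(C2SCCCS2)c(OC(=C)c2ccc(OC)c(-c3c(OCc4ccccc4)cc(OCc4ccccc4)c4c(=O)cc(-c5ccc(OCc6ccccc6)cc5)oc34)c2)c1
F6 | step 7 | 2-[2-(benzyloxy)-4-methoxy-6-({1-[4-methoxy-3-(trimethylstannyl)phenyl]ethenyl}oxy)phenyl]-1,3-dioxolane | COc1cc(OCc2ccccc2)c(C2OCCO2)c(OC(=C)c2ccc(OC)c([Sn](C)(C)C)c2)c1
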